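All runs come from a simulation with constants of no real substance; noise was put on by code.

Divide by the catalyst.

| flask | starting material | second substrate | precatalyst | remark | time |
|---|---|---|---|---|---|
| noon | 0.050 M | 0.025 M (fed, over 80 s) | 0.17 mM | run made earlier |  |
| dawn | 0.050 M | 0.025 M (fed, over 80 s) | 0.38 mM | run made earlier |  |
| midnight | 0.050 M | 0.038 M (fed, over 80 s) | 0.25 mM | run made earlier |  |
| flask | 0.050 M | 0.0250 M (fed, over 80 s) | 0.25 mM |  | 15 min |

| run | time / min | target / % | starting material / % |
|---|---|---|---|
| noon | 1.00 | 0 | 99.5 |
| noon | 2.00 | 0.5 | 100.3 |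
| noon | 5.00 | 2.2 | 97.1 |
| noon | 12.0 | 11.6 | 88.2 |
| dawn | 3.00 | 2.0 | 98.2 |
| dawn | 6.00 | 7.4 | 92.7 |
| dawn | 10.0 | 18.8 | 81.5 |
| dawn | 12.0 | 25.6 | 75.3 |
| midnight | 3.00 | 0 | 99.2 |
| midnight | 6.00 | 4.7 | 95.4 |
| midnight | 10.0 | 11.6 | 89.2 |
| midnight | 12.0 | 15.0 | 84.7 |

(scatter of a reading: 0.5 percentage points)

- steps thought possible: precatalyst -> free catalyst; catalyst intermediate B -> free catalyst + second product; second substrate + free catalyst <-> catalyst intermediate B; catalyst intermediate A -> free catalyst + target; starting material + free catalyst <-> catalyst intermediate A

* how much target the flask holds at 15 min, in percent of the starting material charged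
* how much starting material the flask holds at 15 min, in percent of the starting material charged

I read the last rows first, and I divide each target reading by the precatalyst charged. In the noon run this gives 0.682 mM⁻¹ at 12.0 min. In the dawn run it gives 0.674 mM⁻¹, and the two agree within the scatter, so I treat both loadings as lying on one curve. The midnight run, with 0.038 M of second substrate, reads lower, at 0.600 mM⁻¹. The flask has the 0.0250 M of the other two runs, so I leave the midnight run aside.

Now I read down the dawn column. Between 6.00 min and 10.0 min the target rises by 0.0285 min⁻¹ of the charge. Between 10.0 min and 12.0 min it rises faster, by 0.0340 min⁻¹, so in the dawn run I read an induction period that is still fading, as far as these scattered readings can show it. I hold the later rate steady, which is my cautious choice, and I get 0.942 mM⁻¹. For 0.050 M of starting material and 0.0250 M of second substrate, this is my estimate of the specific yield at 15 min, the fraction of starting material turned into target per mM of precatalyst charged. At 0.25 mM it gives 23.6% target. The last noon row sums to 99.8%, so I expect 76.4% starting material.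

The forecast says 24.3% target and 75.7% starting material, a little more target than mine, on the ground that “The specific rate is still rising”.

    precatalyst → free catalyst (k = 0.0670 min⁻¹)
    catalyst intermediate B → free catalyst + second product (k = 4.10 min⁻¹)
    second substrate + free catalyst ⇌ catalyst intermediate B (K = 31.0 M⁻¹, k = 260 M⁻¹ min⁻¹)
    catalyst intermediate A → free catalyst + target (k = 22.0 min⁻¹)
    starting material + free catalyst ⇌ catalyst intermediate A (K = 330 M⁻¹, k = 540 M⁻¹ min⁻¹)

The flask holds 24.2% target and 75.6% starting material at 15 min. At that time 36.6% of the catalyst charged is still precatalyst. The specific yield of this flask is 0.968 mM⁻¹, against the 0.942 mM⁻¹ I carried. Applied to the flask with half the precatalyst, 0.942 mM⁻¹ gives 11.8%, and that flask holds 12.6% target.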